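**Strategy.** On the 1,2-dioxane ring (O1–O2–C3–C4–C5–C6) the C3 acetate arm, the C4 ethyl and the C6 ethyl share one face. The first carbons of the C3 and C6 substituents can therefore be joined as an etheno bridge. This gives a 2,3-dioxabicyclo[2.2.2]oct-5-ene, disconnected by [4+2] cycloreversion into dioxygen and a cyclohexa-1,3-diene. In the forward direction singlet oxygen forms O1–C6 and O2–C3 at once, closes the dioxane, and sets C3 and C6 from the C4 centre. The precursor is an (S)-5-ethylcyclohexa-1,3-diene bearing at C1 a (4R)-4-(silyloxymethyl)hexyl chain. Oxidative excision of the bridge then releases both arms.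

Key step: step 11

Remark on locants: monocyclic peroxides carry the target numbering (O1, O2, C3–C6). In the bicyclic peroxide, C1 is the quaternary bridgehead (target C6) and C4 is the CH bridgehead (target C3). C7 is the CH2 next to C1, and C8 is the ethyl-bearing carbon next to C4 (target C4).

Remark on design: the chain stereocentre is set by auxiliary-controlled alkylation, so the diene is a single diastereomer. The primary TBS ether (TBS = tert-butyldimethylsilyl) is inert to every reagent up to the esterification medium, where it is cleaved. The bridge is excised without a metal that could attack the O–O bond.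

Assumption: the ring fragment is obtained in high but not perfect enantiomeric purity. Because the chain fragment is a single enantiomer, the minor ring enantiomer travels as a diastereomer. It is to be removed by chromatography at the bicyclic peroxide stage.

Step 1
Reactants: 1 (4S)-4-benzyl-1,3-oxazolidin-2-one; 2 butanoyl chloride
Product: 3 (4S)-4-benzyl-3-butanoyl-1,3-oxazolidin-2-one
Conditions: Et3N, DMAP (cat.), CH2Cl2, 0 °C → rt
Reagents that add atoms: none
Why: DMAP-catalysed N-acylation of an oxazolidinone with an acid chloride is routine and touches no stereocentre.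

Step 2
Reactants: 3 (4S)-4-benzyl-3-butanoyl-1,3-oxazolidin-2-one; 4 allyl iodide (3-iodoprop-1-ene)
Product: 6 (4S)-4-benzyl-3-[(2R)-2-ethylpent-4-enoyl]-1,3-oxazolidin-2-one, via sodium Z-enolate 5 (not isolated)
Conditions: NaN(SiMe3)2, THF, −78 °C; then 4, −78 → −40 °C
Reagents that add atoms: none
Why: In this Evans asymmetric alkylation the benzyl group shields one face of the chelated Z-enolate, so the reactive allyl iodide enters from the other face and sets the (R) centre that becomes the chain stereocentre, any minor diastereomer being removable by chromatography.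

Step 3
Reactants: 6 (4S)-4-benzyl-3-[(2R)-2-ethylpent-4-enoyl]-1,3-oxazolidin-2-one
Product: 7 (2R)-2-ethylpent-4-en-1-ol
Conditions: LiBH4, H2O (1 equiv), Et2O, 0 °C
Reagents that add atoms: none
Why: Reductive cleavage of the N-acyl oxazolidinone by LiBH4 gives the primary alcohol without epimerisation, spares the terminal alkene and returns the auxiliary.

Step 4
Reactants: 7 (2R)-2-ethylpent-4-en-1-ol
Product: 8 tert-butyl{[(2R)-2-ethylpent-4-en-1-yl]oxy}dimethylsilane
Conditions: TBSCl, imidazole, CH2Cl2, rt
Reagents that add atoms: tert-butyldimethylsilyl chloride, CC(C)(C)[Si](C)(C)Cl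
Why: Imidazole-promoted silylation of an unhindered primary alcohol is standard protecting-group chemistry.

Step 5
Reactants: 8 tert-butyl{[(2R)-2-ethylpent-4-en-1-yl]oxy}dimethylsilane
Product: 10 tert-butyl{[(2R)-2-ethyl-5-iodopentyl]oxy}dimethylsilane, via alkylzirconocene chloride 9 (not isolated)
Conditions: Cp2Zr(H)Cl, THF, rt, dark; then I2, 0 °C
Reagents that add atoms: iodine, II
Why: In this hydrozirconation–iodinolysis, zirconium adds to the terminal carbon of the monosubstituted alkene and I2 cleaves the C–Zr bond to the primary iodide, leaving the silyl ether and the remote stereocentre untouched.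

Step 6
Reactants: 11 butanal; 12 but-3-en-2-one (methyl vinyl ketone)
Product: 13 (2S)-2-ethyl-5-oxohexanal
Conditions: (R)-2-[methoxy(diphenyl)methyl]pyrrolidine (5 mol %), ethyl 3,4-dihydroxybenzoate (20 mol %), neat, 4 °C
Reagents that add atoms: none
Why: In this enamine-catalysed asymmetric Michael addition the E-enamine of butanal is attacked on the face remote from the CPh2OMe group, which with the (R)-catalyst sets the (S) centre that becomes C4 of the target.

Step 7
Reactants: 13 (2S)-2-ethyl-5-oxohexanal
Product: 14 (4S)-4-ethylcyclohex-2-en-1-one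
Conditions: LiOH, i-PrOH, rt
Reagents that add atoms: none
Why: Intramolecular aldol condensation of the methyl ketone onto the aldehyde closes the six-membered enone, and short contact with the mild base keeps the ethyl-bearing centre (now γ to the carbonyl) intact.

Step 8
Reactants: 14 (4S)-4-ethylcyclohex-2-en-1-one; 10 tert-butyl{[(2R)-2-ethyl-5-iodopentyl]oxy}dimethylsilane
Product: 16 (4S)-4-ethyl-6-[(4R)-4-(TBSO-methyl)hexyl]cyclohex-2-en-1-one (C6 epimers), via lithium dienolate 15 (not isolated)
Conditions: LiN(i-Pr)2, THF, −78 °C; then 10, DMPU, −78 → 0 °C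
Reagents that add atoms: none
Why: Kinetic α′-deprotonation gives the cross-conjugated dienolate, whose SN2 C-alkylation by the primary iodide is helped by DMPU, and the C6 epimer mixture does not matter because C6 becomes sp2 in the next step.

Step 9
Reactants: 16 (4S)-4-ethyl-6-[(4R)-4-(TBSO-methyl)hexyl]cyclohex-2-en-1-one
Product: 18 (4S)-4-ethyl-2-[(4R)-4-(TBSO-methyl)hexyl]cyclohexa-1,5-dien-1-yl trifluoromethanesulfonate, via lithium dienolate 17 (not isolated)
Conditions: LiN(i-Pr)2, THF, −78 → −40 °C; then N-(5-chloropyridin-2-yl)bis(trifluoromethanesulfonimide), −78 → 0 °C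
Reagents that add atoms: N-(5-chloropyridin-2-yl)bis(trifluoromethanesulfonimide), FC(F)(F)S(=O)(=O)N(c1ccc(Cl)cn1)S(=O)(=O)C(F)(F)F
Why: Kinetic enolisation at the only remaining α′-hydrogen followed by O-sulfonylation (enol triflate formation) fixes the diene positions, while the γ-hydrogen at the stereocentre is not removed under kinetic conditions.

Step 10
Reactants: 18 (4S)-4-ethyl-2-[(4R)-4-(TBSO-methyl)hexyl]cyclohexa-1,5-dien-1-yl trifluoromethanesulfonate
Product: 19 (5S)-5-ethyl-1-[(4R)-4-({[tert-butyl(dimethyl)silyl]oxy}methyl)hexyl]cyclohexa-1,3-diene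
Conditions: Pd(OAc)2 (5 mol %), PPh3 (10 mol %), HCO2H, Et3N, DMF, 50 °C
Reagents that add atoms: none
Why: Palladium-catalysed formate reduction of the enol triflate (oxidative addition to zerovalent palladium, formate exchange, loss of CO2, reductive elimination) replaces OTf by H without moving either double bond.

Step 11
Reactants: 19 (5S)-5-ethyl-1-[(4R)-4-({[tert-butyl(dimethyl)silyl]oxy}methyl)hexyl]cyclohexa-1,3-diene
Product: 20 (1S,4R,8S)-1-[(4R)-4-({[tert-butyl(dimethyl)silyl]oxy}methyl)hexyl]-8-ethyl-2,3-dioxabicyclo[2.2.2]oct-5-ene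
Conditions: O2, tetraphenylporphyrin (cat.), visible light, CH2Cl2, −78 °C
Reagents that add atoms: dioxygen, O=O
Why: Sensitised singlet oxygen adds to the s-cis-locked diene of 19 in a concerted suprafacial [4+2] cycloaddition, the ascaridole-type photooxygenation known for cyclohexa-1,3-dienes, and forms the bonds O2–C1 and O3–C4 of 20 (O1–C6 and O2–C3 of the target) in one event. The ring closure is a bridging cycloaddition across the diene termini: the O–O unit spans C1 and C4, so the saturated 1,2-dioxane (O2, O3, C4, C8, C7, C1) closes as a boat and C5=C6 remains as the etheno bridge. C1 and C4 are tied to each other by suprafaciality, and their absolute sense is controlled by the C5 ethyl stereocentre of 19, which sends oxygen to the opposite face and so ends up on C8 syn to the etheno bridge, that is cis to both future arms. Full substitution at C1 does not slow the reaction, since the ring already holds that carbon in the cisoid geometry. Two selectivities are needed: facial selectivity, secured only by the single ethyl group and therefore expected to be moderate, so that the syn adduct has to be removed by chromatography, and [4+2] over ene reaction at the trisubstituted C1=C2 bond, which the locked diene, the aprotic solvent and the low temperature favour.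

Step 12
Reactants: 20 (1S,4R,8S)-1-[(4R)-4-(TBSO-methyl)hexyl]-8-ethyl-2,3-dioxabicyclo[2.2.2]oct-5-ene
Product: 22 (3R,4S,6S)-4-ethyl-6-[(4R)-4-(TBSO-methyl)hexyl]-1,2-dioxane-3,6-dicarbaldehyde, via cis-diol 21 (not isolated)
Conditions: OsO4 (cat.), NMO, acetone/H2O, rt; then NaIO4, 0 °C → rt; crude product used at once
Reagents that add atoms: osmium tetroxide (catalytic oxygen carrier), O=[Os](=O)(=O)=O; N-methylmorpholine N-oxide, C[N+]1([O-])CCOCC1; water, O
Why: Catalytic OsO4/NMO dihydroxylation is known to leave the O–O bond of 2,3-dioxabicyclo[2.2.2]oct-5-enes intact (diol expected anti to the peroxide bridge), and periodate glycol cleavage in the same flask erases the two carbinol centres and excises the carbocycle without touching C3, C4 or C6.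

Step 13
Reactants: 22 (3R,4S,6S)-4-ethyl-6-[(4R)-4-(TBSO-methyl)hexyl]-1,2-dioxane-3,6-dicarbaldehyde
Product: 23 (3S,4S,6S)-3,6-diethenyl-4-ethyl-6-[(4R)-4-(TBSO-methyl)hexyl]-1,2-dioxane
Conditions: Ph3PCH3Br, KN(SiMe3)2, THF, 0 °C; then 22, −78 → 0 °C
Reagents that add atoms: methyltriphenylphosphonium bromide, C[P+](c1ccccc1)(c1ccccc1)c1ccccc1.[Br-]
Why: In this double Wittig methylenation the non-stabilised ylide adds to both aldehydes at −78 °C faster than it can remove the C3 hydrogen, and dialkyl peroxides tolerate phosphorus ylides at low temperature.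

Step 14
Reactants: 23 (3S,4S,6S)-3,6-diethenyl-4-ethyl-6-[(4R)-4-(TBSO-methyl)hexyl]-1,2-dioxane
Product: 25 2-{(3S,4S,6S)-6-ethenyl-4-ethyl-6-[(4R)-4-(TBSO-methyl)hexyl]-1,2-dioxan-3-yl}ethan-1-ol, via alkyldisiamylborane 24 (not isolated)
Conditions: Sia2BH (1.2 equiv, from BH3·THF and 2-methylbut-2-ene), THF, 0 °C; then NaBO3·4H2O, THF/H2O, rt
Reagents that add atoms: sodium perborate tetrahydrate, [Na+].[O-]OB=O.O.O.O.O
Why: In this Brown hydroboration–oxidation the bulky dialkylborane places boron on the terminal carbon and prefers the C3 vinyl (allylic CH) over the C6 vinyl (fully substituted allylic carbon), and both borane addition and perborate oxidation are tolerated by cyclic peroxides.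

Step 15
Reactants: 25 2-{(3S,4S,6S)-6-ethenyl-4-ethyl-6-[(4R)-4-(TBSO-methyl)hexyl]-1,2-dioxan-3-yl}ethan-1-ol
Product: 26 2-{(3S,4S,6S)-4,6-diethyl-6-[(4R)-4-(TBSO-methyl)hexyl]-1,2-dioxan-3-yl}ethan-1-ol
Conditions: KO2CN=NCO2K, AcOH, MeOH/CH2Cl2, 0 °C → rt
Reagents that add atoms: none
Why: Diimide reduction transfers H2 to the monosubstituted alkene in a concerted step and is the classical way to saturate C=C beside an O–O bond, which catalytic hydrogenation would cleave.

Step 16
Reactants: 26 2-{(3S,4S,6S)-4,6-diethyl-6-[(4R)-4-(TBSO-methyl)hexyl]-1,2-dioxan-3-yl}ethan-1-ol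
Product: 27 2-{(3S,4S,6S)-4,6-diethyl-6-[(4R)-4-(TBSO-methyl)hexyl]-1,2-dioxan-3-yl}acetic acid
Conditions: TEMPO (cat.), PhI(OAc)2, MeCN/H2O, rt
Reagents that add atoms: water, O
Why: Oxoammonium (TEMPO/PhI(OAc)2) oxidation takes the primary alcohol through the aldehyde hydrate to the acid under nearly neutral conditions, which avoid β-elimination of the peroxide and keep the silyl ether.

Step 17
Reactants: 27 2-{(3S,4S,6S)-4,6-diethyl-6-[(4R)-4-(TBSO-methyl)hexyl]-1,2-dioxan-3-yl}acetic acid
Product: 28 methyl 2-{(3S,4S,6S)-4,6-diethyl-6-[(4R)-4-(hydroxymethyl)hexyl]-1,2-dioxan-3-yl}acetate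
Conditions: HCl (cat., methanolic), MeOH, 0 °C → rt
Reagents that add atoms: methanol, CO
Why: Fischer esterification of the unhindered acid and acid-catalysed methanolysis of the primary TBS ether run in the same medium, to which a dialkyl peroxide is inert.

Step 18
Reactants: 28 methyl 2-{(3S,4S,6S)-4,6-diethyl-6-[(4R)-4-(hydroxymethyl)hexyl]-1,2-dioxan-3-yl}acetate
Product: 29 methyl 2-{(3S,4S,6S)-4,6-diethyl-6-[(4R)-4-formylhexyl]-1,2-dioxan-3-yl}acetate
Conditions: Dess–Martin periodinane, CH2Cl2, 0 °C → rt
Reagents that add atoms: none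
Why: Dess–Martin oxidation gives the α-branched aldehyde under non-basic conditions, so neither the chain stereocentre nor the β-peroxy ester is endangered.

Step 19
Reactants: 30 1-phenyl-1H-tetrazole-5-thiol; 31 1-bromopropane
Product: 32 1-phenyl-5-(propylsulfanyl)-1H-tetrazole
Conditions: K2CO3, acetone, reflux
Reagents that add atoms: none
Why: SN2 S-alkylation of the acidic heteroaryl thiol with a primary bromide is straightforward.

Step 20
Reactants: 32 1-phenyl-5-(propylsulfanyl)-1H-tetrazole
Product: 33 1-phenyl-5-(propane-1-sulfonyl)-1H-tetrazole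
Conditions: H2O2 (30 % aq.), (NH4)6Mo7O24·4H2O (cat.), EtOH, 0 °C → rt
Reagents that add atoms: hydrogen peroxide, OO
Why: Molybdate-catalysed peroxide oxidation of the sulfide to the sulfone is the standard preparation of these olefination reagents.

Step 21
Reactants: 33 1-phenyl-5-(propane-1-sulfonyl)-1H-tetrazole; 29 methyl 2-{(3S,4S,6S)-4,6-diethyl-6-[(4R)-4-formylhexyl]-1,2-dioxan-3-yl}acetate
Product: 35 methyl 2-{(3S,4S,6S)-4,6-diethyl-6-[(4R,5E)-4-ethyloct-5-en-1-yl]-1,2-dioxan-3-yl}acetate (target), via potassium sulfonyl carbanion 34 (not isolated)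
Conditions: KN(SiMe3)2 (slightly less than 33), DME, −60 °C; then 29, −60 °C → rt
Reagents that add atoms: none
Why: In this Julia–Kocienski olefination the pre-formed potassium carbanion adds to the α-branched aldehyde, and Smiles rearrangement with anti elimination should favour the E-alkene in DME, while the absence of free amide base spares the ester, C3–H and the chain stereocentre.

**Compound list**

1 | (4S)-4-benzyl-1,3-oxazolidin-2-one | O=C1N[C@@H](Cc2ccccc2)CO1 | starting material
2 | butanoyl chloride | CCCC(=O)Cl | starting material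
3 | (4S)-4-benzyl-3-butanoyl-1,3-oxazolidin-2-one | CCCC(=O)N1[C@@H](Cc2ccccc2)COC1=O | intermediate
4 | allyl iodide | C=CCI | starting material
5 | sodium Z-enolate of 3 | CC/C=C(\[O-])N1[C@@H](Cc2ccccc2)COC1=O.[Na+] | intermediate
6 | (4S)-4-benzyl-3-[(2R)-2-ethylpent-4-enoyl]-1,3-oxazolidin-2-one | C=CC[C@@H](CC)C(=O)N1[C@@H](Cc2ccccc2)COC1=O | intermediate
7 | (2R)-2-ethylpent-4-en-1-ol | C=CC[C@@H](CC)CO | intermediate
8 | tert-butyl{[(2R)-2-ethylpent-4-en-1-yl]oxy}dimethylsilane | C=CC[C@@H](CC)CO[Si](C)(C)C(C)(C)C | intermediate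
9 | chlorobis(cyclopentadienyl)[(4R)-4-(TBSO-methyl)hexyl]zirconium | Cl[Zr](CCC[C@@H](CC)CO[Si](C)(C)C(C)(C)C)(C1C=CC=C1)C1C=CC=C1 | intermediate
10 | tert-butyl{[(2R)-2-ethyl-5-iodopentyl]oxy}dimethylsilane | ICCC[C@@H](CC)CO[Si](C)(C)C(C)(C)C | intermediate
11 | butanal | CCCC=O | starting material
12 | but-3-en-2-one | CC(=O)C=C | starting material
13 | (2S)-2-ethyl-5-oxohexanal | O=C[C@@H](CC)CCC(C)=O | intermediate
14 | (4S)-4-ethylcyclohex-2-en-1-one | O=C1C=C[C@@H](CC)CC1 | intermediate
15 | lithium (4S)-4-ethylcyclohexa-1,5-dien-1-olate | [Li+].[O-]C1=CC[C@H](CC)C=C1 | intermediate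
16 | (4S)-4-ethyl-6-[(4R)-4-(TBSO-methyl)hexyl]cyclohex-2-en-1-one, C6 epimers | O=C1C=C[C@@H](CC)CC1CCC[C@@H](CC)CO[Si](C)(C)C(C)(C)C | intermediate
17 | lithium dienolate of 16 | [Li+].[O-]C1=C(CCC[C@@H](CC)CO[Si](C)(C)C(C)(C)C)C[C@H](CC)C=C1 | intermediate
18 | (4S)-4-ethyl-2-[(4R)-4-(TBSO-methyl)hexyl]cyclohexa-1,5-dien-1-yl trifluoromethanesulfonate | CC(C)(C)[Si](C)(C)OC[C@H](CC)CCCC1=C(OS(=O)(=O)C(F)(F)F)C=C[C@@H](CC)C1 | intermediate
19 | (5S)-5-ethyl-1-[(4R)-4-(TBSO-methyl)hexyl]cyclohexa-1,3-diene | CC(C)(C)[Si](C)(C)OC[C@H](CC)CCCC1=CC=C[C@@H](CC)C1 | intermediate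
20 | (1S,4R,8S)-1-[(4R)-4-(TBSO-methyl)hexyl]-8-ethyl-2,3-dioxabicyclo[2.2.2]oct-5-ene | CC(C)(C)[Si](C)(C)OC[C@H](CC)CCC[C@@]1(C=C2)C[C@H](CC)[C@H]2OO1 | intermediate
21 | (1S,4R,5R,6S,8S)-1-[(4R)-4-(TBSO-methyl)hexyl]-8-ethyl-2,3-dioxabicyclo[2.2.2]octane-5,6-diol (cis-diol drawn anti to the O–O bridge; either face leads to 22) | CC(C)(C)[Si](C)(C)OC[C@H](CC)CCC[C@@]1([C@@H](O)[C@H]2O)C[C@H](CC)[C@H]2OO1 | intermediate
22 | (3R,4S,6S)-4-ethyl-6-[(4R)-4-(TBSO-methyl)hexyl]-1,2-dioxane-3,6-dicarbaldehyde | CC(C)(C)[Si](C)(C)OC[C@H](CC)CCC[C@@]1(C=O)C[C@H](CC)[C@H](C=O)OO1 | intermediate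
23 | (3S,4S,6S)-3,6-diethenyl-4-ethyl-6-[(4R)-4-(TBSO-methyl)hexyl]-1,2-dioxane | CC(C)(C)[Si](C)(C)OC[C@H](CC)CCC[C@@]1(C=C)C[C@H](CC)[C@H](C=C)OO1 | intermediate
24 | bis(3-methylbutan-2-yl)borane adduct at the C3 vinyl of 23 | CC(C)(C)[Si](C)(C)OC[C@H](CC)CCC[C@@]1(C=C)C[C@H](CC)[C@H](CCB(C(C)C(C)C)C(C)C(C)C)OO1 | intermediate
25 | 2-{(3S,4S,6S)-6-ethenyl-4-ethyl-6-[(4R)-4-(TBSO-methyl)hexyl]-1,2-dioxan-3-yl}ethan-1-ol | CC(C)(C)[Si](C)(C)OC[C@H](CC)CCC[C@@]1(C=C)C[C@H](CC)[C@H](CCO)OO1 | intermediate
26 | 2-{(3S,4S,6S)-4,6-diethyl-6-[(4R)-4-(TBSO-methyl)hexyl]-1,2-dioxan-3-yl}ethan-1-ol | CC(C)(C)[Si](C)(C)OC[C@H](CC)CCC[C@@]1(CC)C[C@H](CC)[C@H](CCO)OO1 | intermediate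
27 | 2-{(3S,4S,6S)-4,6-diethyl-6-[(4R)-4-(TBSO-methyl)hexyl]-1,2-dioxan-3-yl}acetic acid | CC(C)(C)[Si](C)(C)OC[C@H](CC)CCC[C@@]1(CC)C[C@H](CC)[C@H](CC(=O)O)OO1 | intermediate
28 | methyl 2-{(3S,4S,6S)-4,6-diethyl-6-[(4R)-4-(hydroxymethyl)hexyl]-1,2-dioxan-3-yl}acetate | OC[C@H](CC)CCC[C@@]1(CC)C[C@H](CC)[C@H](CC(=O)OC)OO1 | intermediate
29 | methyl 2-{(3S,4S,6S)-4,6-diethyl-6-[(4R)-4-formylhexyl]-1,2-dioxan-3-yl}acetate | O=C[C@H](CC)CCC[C@@]1(CC)C[C@H](CC)[C@H](CC(=O)OC)OO1 | intermediate
30 | 1-phenyl-1H-tetrazole-5-thiol | Sc1nnnn1-c1ccccc1 | starting material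
31 | 1-bromopropane | CCCBr | starting material
32 | 1-phenyl-5-(propylsulfanyl)-1H-tetrazole | CCCSc1nnnn1-c1ccccc1 | intermediate
33 | 1-phenyl-5-(propane-1-sulfonyl)-1H-tetrazole | CCCS(=O)(=O)c1nnnn1-c1ccccc1 | intermediate
34 | potassium α-sulfonyl carbanion of 33 | CC[CH-]S(=O)(=O)c1nnnn1-c1ccccc1.[K+] | intermediate
35 | methyl 2-{(3S,4S,6S)-4,6-diethyl-6-[(4R,5E)-4-ethyloct-5-en-1-yl]-1,2-dioxan-3-yl}acetate | CC/C=C/[C@H](CC)CCC[C@@]1(CC)C[C@H](CC)[C@H](CC(=O)OC)OO1 | target

**Where the stereochemistry is set**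
- The chain centre is set in step 2.
- C4 is set in step 6.
- C3 and C6 are set in step 11.
- The E-alkene is set in step 21.
- The only centres later exposed next to a carbonyl group are C3 in 22 and the chain centre in 29. Both are handled cold and without free base.

Total steps: 21. Longest linear sequence: 17 (steps 1–5, 8–18, 21).

**Steps most likely to fail**

**Step 11.** Singlet oxygen is small and very reactive. It may discriminate poorly between the two diene faces, and hydrogen abstraction (ene hydroperoxidation) may drain material.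

The fallback runs from 19 back to 20 and oxygenates without singlet oxygen.
- Ground-state O2 is passed through a dilute CH2Cl2 solution of 19 at −78 °C in the dark. Catalytic tris(4-bromophenyl)ammoniumyl hexachloroantimonate, (4-BrC6H4)3N SbCl6, and 2,6-di-tert-butylpyridine are present.
- One-electron oxidation gives the diene radical cation, which captures triplet oxygen stepwise and passes the hole on in a chain. This is a known way from alkylated cyclohexa-1,3-dienes and steroidal 5,7-dienes to the same kind of endoperoxide.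
- This manifold has no ene channel.
- The first C–O bond forms at the less substituted terminus next to the stereocentre, where the ethyl group should be felt more strongly.
- No new compound arises (F0).

**Step 13.** The α-peroxy aldehyde at C3 may lose its α-hydrogen to the ylide. That would lead to epimerisation or Kornblum–DeLaMare-type O–O cleavage before olefination.

The fallback runs from 20 directly to 23 and bypasses steps 12 and 13 by ring-opening metathesis.
- Compound 20 is stirred under ethylene with the phosphine-free second-generation Hoveyda–Grubbs catalyst, (H2IMes)Cl2Ru(=CH-2-(i-PrO)C6H4), in CH2Cl2 at room temperature.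
- Release of the bicyclo[2.2.2]octene strain drives the opening, and excess ethylene caps both ends as vinyl groups.
- No carbonyl intermediate and no base are involved.
- Ring opening of bicyclo[2.2.2]octenes under ethylene is known, and so is ruthenium alkylidene metathesis beside cyclic peroxides. Their combination on this substrate is the open point.
- No new compound arises (F0).

**Step 14.** The borane may not distinguish the two monosubstituted alkenes well enough, which would give regioisomeric and doubly hydroborated material.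

The fallback runs from 22 back to 28 and tells the two ends apart one stage earlier, at the carbonyl carbons themselves.
- Compound 22 is treated at −78 °C with one equivalent of Ph3P=CHOMe, made from Ph3P(CH2OMe)Cl and KN(SiMe3)2. The ylide should take the C3 aldehyde (α-CH) ahead of the C6 aldehyde (α-quaternary) and give the enol ether aldehyde F1.
- Ph3P=CH2 then converts the remaining aldehyde into the vinyl enol ether F2.
- Pyridinium chlorochromate, C5H5NH[CrO3Cl], in CH2Cl2 oxidises the methyl enol ether directly to the methyl ester. This is a known enol ether to ester oxidation, and it gives the vinyl ester F3.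
- Diimide, as in step 15, gives the silylated ester F4.
- Methanolic HCl, as in step 17, removes the silyl group to give 28.

Further compounds
F0 | step 11 | none | none
F0 | step 13 | none | none
F1 | step 14 | 4-ethyl-3-(2-methoxyethenyl)-6-[(4R)-4-(TBSO-methyl)hexyl]-1,2-dioxane-6-carbaldehyde, ring configuration as in 22, E/Z mixture | CC(C)(C)[Si](C)(C)OC[C@H](CC)CCC[C@@]1(C=O)C[C@H](CC)[C@H](C=COC)OO1
F2 | step 14 | 6-ethenyl-4-ethyl-3-(2-methoxyethenyl)-6-[(4R)-4-(TBSO-methyl)hexyl]-1,2-dioxane, ring configuration as in 23, E/Z mixture | CC(C)(C)[Si](C)(C)OC[C@H](CC)CCC[C@@]1(C=C)C[C@H](CC)[C@H](C=COC)OO1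
F3 | step 14 | methyl 2-{(3S,4S,6S)-6-ethenyl-4-ethyl-6-[(4R)-4-(TBSO-methyl)hexyl]-1,2-dioxan-3-yl}acetate | CC(C)(C)[Si](C)(C)OC[C@H](CC)CCC[C@@]1(C=C)C[C@H](CC)[C@H](CC(=O)OC)OO1
F4 | step 14 | methyl 2-{(3S,4S,6S)-4,6-diethyl-6-[(4R)-4-(TBSO-methyl)hexyl]-1,2-dioxan-3-yl}acetate | CC(C)(C)[Si](C)(C)OC[C@H](CC)CCC[C@@]1(CC)C[C@H](CC)[C@H](CC(=O)OC)OO1
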